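| setting | east | west | flask |
|---|---|---|---|
| starting material | 1.7 M | 1.7 M | 1.7 M |
| reagent | 1.3 equiv | 1.3 equiv | 1.30 equiv |
| second substrate | 0.13 equiv | 0.30 equiv | 0.200 equiv |
| remark | run made earlier | run made earlier |  |
| time |  |  | 4.0 h |

| run | time / h | target / % | starting material / % |
|---|---|---|---|
| east | 0.0833 | 22 | 79 |
| east | 0.250 | 29 | 72 |
| east | 0.833 | 26 | 75 |
| east | 2.50 | 16 | 85 |
| west | 0.0833 | 24 | 79 |
| west | 0.250 | 29 | 71 |
| west | 0.833 | 24 | 73 |
| west | 2.50 | 16 | 85 |

(scatter of a reading: 1.5 percentage points)

* the best time, 4.0 h at the latest, for target
* the amount of target, in percent of the starting material charged, at that time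

- the analysis behind the earlier runs scatters by 1.5 percentage points, standard deviation

**Time first.** Time is the setting to watch on the flask, charged with 0.200 equiv of second substrate. The east and west runs, at 0.13 equiv and 0.30 equiv, read 29 % and 29 % of target at 0.250 h, so these two readings of target do not tell the two charges apart.

**Back-ratio.** Starting material and target add up to about 101 % in the last east reading, so one number describes the mix: starting material per unit of target, the position of a drifting quasi-equilibrium. Pooling both runs, it reads 2.96 at 0.833 h and 5.31 at 2.50 h, and that climb per hour is the back-ratio drift, 1.41 h⁻¹.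

**On arrival.** Carried back to 0.250 h, the drift gives a back-ratio of 2.14, a ceiling of 31.8 % target. The readings stand lower than that, so this reckoning expects target still rising there and puts the best in the flask somewhat later, between that reading and the ceiling. Carried forward to 4.0 h, the drift leaves 11.9 % target, so the flask should not be left standing.

**Result.** The forecast, which sees “a fast approach to a quasi-equilibrium that slowly drifts back”, puts the best at 0.25 h with 29.3 %, earlier than this reckoning. The flask gives 30.5 % at 0.302 h.

    starting material + reagent ⇌ target (K = 0.582 L mol⁻¹, k = 0.0345 L mol⁻¹ min⁻¹)
    second substrate + reagent ⇌ second product (K = 1.07 L mol⁻¹, k = 0.0646 L mol⁻¹ min⁻¹)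
    2 reagent → self-condensation product (k = 0.0148 L mol⁻¹ min⁻¹)

**Next flask.** At 4.00 h the flask holds 11.5 % of target, against the 11.9 % reckoned from the drift. A neighbouring flask with 0.0500 equiv of second substrate in place of 0.200 equiv gets the same reckoning, since the drift carries no term for second substrate, and so again 11.9 %. That neighbour peaks at 31.6 % and holds 11.0 % of target at 4.00 h.

All runs were generated by integration from invented constants; scatter was added.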